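The data were generated by integration with made-up constants; scatter was added.

Take the power of ten as your unit of progress: a first-order decay then becomes a steady walk down a logarithmic scale, and you count decades instead of integrating.

in all of them: substrate 0.36 M; initiator 18 mM
- alder: partner 0.72 M; temperature 70 °C; run made earlier
- north-west: partner 0.360 M; temperature 40 °C; time 6.0 min
- west: partner 0.360 M; temperature 70 °C; time 6.0 min

alder run (percent of the substrate charged)

| time / s | target / % | substrate / % |
|---|---|---|
| 10.0 | 10.3 | 89.3 |
| 20.0 | 19.5 | 78.5 |
| 25.0 | 23.9 | 74.8 |
| 40.0 | 36.5 | 65.4 |

(scatter of a reading: 1 percentage point)

* which of the two ends with the higher amount of target, in percent of the substrate charged ("neither" if they lie within 2 percentage points) (north-west / west / neither)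
* target at the end, in percent of the substrate charged, north-west
* target at the end, in percent of the substrate charged, west

- percentages count the substrate that a species holds: one ended chains B counts as two
- what may be going on: initiator -> 2 initiating radical; substrate + initiating radical -> capped initiator + first chain carrier; partner + first chain carrier -> target + second chain carrier; substrate + second chain carrier -> by-product + first chain carrier; 2 second chain carrier -> ended chains A; 2 first chain carrier -> ended chains B; partner -> decomposition product
- the earlier runs do not show what temperature does; that part of a forecast is a guess

Each turn of the chain spends one partner and makes one target. The last alder reading, 36.5% target from 0.36 M substrate, therefore means 0.131 M of partner spent, which leaves 0.589 M of the 0.72 M charged. That is 0.0875 of a decade in 40.0 s. So your carried quantity is D = 457 s, the decade time, meaning the time partner needs to fall by one power of ten.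

West has the same initiator, substrate and temperature, so take D over unchanged. Its 360 s are 0.788 decades, which leaves 16.3% of the partner. With equal charges, that makes 83.7% target.

The weak link is D itself, since it rests on a single reading. Reforge it from the 20.0 s reading: 19.5% target gives D = 449 s, and west then stands at 84.2%. A D that holds as partner falls is the mark of a pseudo-first-order decay, so commit to that figure. Alder was run at 70 °C, so it gives no D for north-west.

The forecast names west, with 73% (55% to 86%) there and a guessed 10% (3% to 27%) in north-west. Its west figure stands lower than mine, on the grounds that “Substrate dependence, initiator fade and partner decomposition may all lower this”.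

The flask gives 83.1% in west and 14.9% in north-west, so west ends higher.

    initiator → 2 initiating radical (k = 2.60 × 10⁻⁵ /s, Ea = 114 kJ/mol)
    substrate + initiating radical → capped initiator + first chain carrier (k = 1.80 × 10⁷ /M/s, Ea = 22.0 kJ/mol)
    partner + first chain carrier → target + second chain carrier (k = 1.70 × 10⁵ /M/s, Ea = 19.0 kJ/mol)
    substrate + second chain carrier → by-product + first chain carrier (k = 1.20 × 10⁶ /M/s, Ea = 21.0 kJ/mol)
    2 second chain carrier → ended chains A (k = 2.50 × 10⁷ /M/s, Ea = 14.0 kJ/mol)
    2 first chain carrier → ended chains B (k = 5.30 × 10⁸ /M/s, Ea = 8.00 kJ/mol)
    partner → decomposition product (k = 5.30 × 10⁻⁵ /s, Ea = 99.0 kJ/mol)
    (constants at 70 °C)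

West's partner ends at 16.0%, against the 16.3% that the decades gave. The gap between the two flasks is mainly the difference in temperature: north-west brought to west's temperature stands at 83.1% instead of 14.9%. Now take a neighbouring flask, west with 0.14 M substrate: D puts the spending of that much partner at 97.8 s, less than the 360 s allowed. That flask ends with 0% substrate, 99.9% target and 60% of its partner.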